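| flask | E | G | time |
|---|---|---|---|
| violet | 0.20 M | 0.260 M | 12 h |
| grey | 0.20 M | 0.520 M | 12 h |
1. which of these there is most of at the end, counted by the E in it, violet (X / L / E / D / Q)
2. which of these there is most of at the end, counted by the E in it, grey (X / L / E / D / Q)
3. amount of the one of these that there is most of at the end, in percent of the E charged, violet
4. amount of the one of these that there is most of at the end, in percent of the E charged, grey
    E + G → L + J (k1 = 0.58 L mol⁻¹ h⁻¹)
    E + G → D + J (k2 = 0.81 L mol⁻¹ h⁻¹)
    G + L → X + J (k3 = 0.94 L mol⁻¹ h⁻¹)
    G + D → X + J (k4 = 0.18 L mol⁻¹ h⁻¹)
    Z ⇌ L, rate k5*(cs5 - [L]) while solid is left; crystals form when [L] > cs5 (cs5 = 0.14 M, k5 = 23 h⁻¹)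
    L ⇌ Q (K6 = 2.2, k6 = 0.15 h⁻¹)
- L is meant together with its Z
- solid, in amounts per volume of the solution: Z
- run time (violet): 12 h

- The 4 questions asked which species led at the end of each flask and how far, and I began with cD, which I drew against cE instead of time, since dividing the rate law of D (steps 2 and 4) by that of E (steps 1 and 2) cancels cG and with it the clock.
- What remained was the share of E taken at the D site, 58.3%, above the even split of 0.5 that serves as zero, and the loss ratio a = k4/(k1+k2) = 0.129, a selectivity factor, which gave, with f the fraction of E left, cD in parts of the E charge = share/(1 − a) · (f^a − f).
- The curve began with a slope, in parts of the E charge, of 0.211 h⁻¹ in violet, and twice that in grey.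
- It crested where cD/cE = k2/k4 = 4.50 (equal constants would put this at 1), which the line placed at f = 9.55% and a height of 43.0%.
- For the clock I let G go by the first addition and nothing else, which made E fall too fast and so gave a floor: f = 11.8% at the end in violet and 0.296% in grey.
- The crest therefore came no earlier than 13.9 h in violet, later than the end of the run, and from 4.32 h in grey.
- In violet the top was flat: at twice the floor of f the line still gave 39.7%, against 42.9% at the floor, so I committed to D between those two figures, above the 36.8% that the L side could hold at most, shared among L, Q and the part of X that it feeds.
- In grey the floor of f gave D of 31.3%, with 26.8% already passed on to X and up to 41.6% on the L side, so I took X there, though my reckoning stopped short of its height.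
- The forecast, made apart from this, gave D at 42% for violet and X at 49% for grey, holding that “the faster-forming and slowly consumed D ends up ahead” in violet.
- The flask gave D at 42.1% in violet with 16.1% of E left, and X at 51.7% in grey, where D stood at 35.4%. With a = 0.129, the 0.82% of E left in grey put the line at 35.5%. In a neighbouring flask, violet with 0.16 M of G, E ended at 37.7%, which put the line at 33.8%, and the flask held D at 33.7%.

The rate constants are those of an exercise, and the outcome is calculated.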